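If each impurity takes one free catalyst out for good, the number to work out before choosing the next run is the poison ratio: moles of impurity charged per mole of free catalyst charged, with 1, the even match, as the zero point of the scale.

| flask | substrate | free catalyst | impurity | temperature | remark | time |
|---|---|---|---|---|---|---|
| grey | 0.40 M | 4.1 mol% | 34 mM | −18 °C | run made earlier |  |
| ochre | 0.40 M | 6.1 mol% | 34 mM | −1 °C | run made earlier |  |
| blue | 0.80 M | 8.2 mol% | 34 mM | −18 °C | run made earlier |  |
| midnight | 0.40 M | 8.2 mol% | 34 mM | −25 °C |  | 2.5 d |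
| noon | 0.40 M | 8.2 mol% | 34 mM | −10 °C |  | 2.5 d |
| dusk | 0.40 M | 8.2 mol% | 34 mM |  | at −25 °C until 20 h, from then on at 5 °C | 2.5 d |
| summer | 0.40 M | 8.2 mol% | 34 mM | 5 °C |  | 2.5 d |

- grey (time / h: product / %, substrate / %): 8.00: 0.6, 96.9; 15.0: 1.8, 96.2; 25.0: 2.7, 96.3; 30.0: 2.9, 94.9; 40.0: 4.1, 94.8; 50.0: 4.5, 93.5
- ochre (time / h: product / %, substrate / %): 1.33: 0.6, 97.3; 2.00: 2.1, 96.3; 3.00: 3.7, 95.3; 6.00: 7.5, 91.0; 10.0: 10.8, 86.8; 15.0: 13.9, 83.7
- blue (time / h: product / %, substrate / %): 4.00: 0.4, 93.7; 8.00: 1.7, 92.8; 15.0: 4.1, 90.5; 25.0: 7.9, 87.8; 50.0: 14.1, 81.2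

(scatter of a reading: 0.5 percentage points)

- the flask that comes out highest in amount of product, in percent of the substrate charged, or "all alike" when all lie within 1.5 percentage points (midnight / noon / dusk / summer / all alike)
- product at the end, in percent of the substrate charged, midnight
- product at the end, in percent of the substrate charged, noon
- product at the end, in percent of the substrate charged, dusk
- product at the end, in percent of the substrate charged, summer



For midnight, noon, dusk and summer, which share one charge:

poison ratio = [impurity] / [free catalyst] = 34 mM / (8.2 mol% × 0.40 M) = 1.04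

That is just above the zero point. Under our rule, each of these flasks, if it runs until its catalyst is used up, keeps this share of its impurity:

impurity left = 1 − 1/ratio = 3.53%

The earlier runs at −18 °C lie on either side of the zero point, grey at 2.07 and blue at 0.518. Product per catalyst charged reads 1.10 in grey and 1.72 in blue after 50.0 h, so blue went further. But blue also holds 0.80 M of substrate, so two settings differ, and we take this reading as a lean our way, not as a proof.

So we don't plan on a catalyst that outlasts its impurity; we want its turnovers early. Ochre at −1 °C reached 2.28 per catalyst in 15.0 h, a faster pace than grey's, though ochre's loading of 6.1 mol% differs from grey's 4.1 mol% as well as its temperature. Our next run is therefore summer: the recipe unchanged, 5 °C from the start, and no cold hold like dusk's 20 h.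

The forecast also names summer, on the ground that “Reaction gains more from warmth than death does”, with 4.2% for midnight, 17% for noon, 27% for dusk and 30% for summer.

The simulation puts summer highest at 42.6%, with dusk at 39.0%, noon at 22.8% and midnight at 4.25%. At the end of summer 10% of the impurity is left and 93.2% of the catalyst stands as spent catalyst. The ratio turns the impurity lost into catalyst charged:

(1 − impurity left) × ratio = 93.6%

That matches the spent share. At 25.0 d summer holds 3.58% of its impurity, against our 3.53%.

    free catalyst + impurity → spent catalyst (k = 6.40 M⁻¹ h⁻¹, Ea = 58.0 kJ mol⁻¹)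
    catalyst intermediate A → catalyst intermediate B (k = 3.10 h⁻¹, Ea = 94.0 kJ mol⁻¹)
    catalyst intermediate B ⇌ free catalyst + product (K = 5.80 M, k = 46.0 h⁻¹, Ea = 79.0 kJ mol⁻¹, ΔH = −29.0 kJ mol⁻¹)
    2 substrate → homo dimer (k = 0.00380 M⁻¹ h⁻¹, Ea = 73.0 kJ mol⁻¹)
    substrate + free catalyst ⇌ catalyst intermediate A (K = 1.40 M⁻¹, k = 2.60 M⁻¹ h⁻¹, Ea = 46.0 kJ mol⁻¹, ΔH = −18.0 kJ mol⁻¹)
    (constants at 5 °C)

The neighbour like summer but with 0.16 M of substrate keeps 34 mM of impurity and the same loading, so its ratio is 2.59, and 61.4% of its impurity should stay once the catalyst is used up. It ends with 61% of the impurity left, spent catalyst at >99.9% and 11.5% of product.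

The numbers in the tables come from a simulation from invented constants; the scatter is artificial.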